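**Retrosynthetic overview**

1. Nakijiquinone J ⇒ hydrolysis of the 2-methoxy group and aminolysis of the 5-methoxy group ⇒ 3-alkyl-2,5-dimethoxy-1,4-benzoquinone + (S)-2-methylbutylamine.
2. Rearranged decalin (8β,9β-dimethyl, 10α-H, Δ5(6)) ⇒ 8α-hydroxydrimane, by a H-9→C-8 / CH3-10→C-9 / H-5→C-10 shift cascade ended by loss of H-6; the three stereocentres are relayed from sclareolide.
3. C-11–C-3′ bond ⇒ photoredox decarboxylative radical addition of ring-opened sclareolide carboxylate to 2,5-dimethoxy-1,4-benzoquinone.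
4. Ring order: no ring is built; the decalin (from (+)-sclareolide) and the quinone ring are bought, and the decalin is only reorganised after the coupling.

Assumption: natural (+)-sclareolide, 2,5-dimethoxy-1,4-benzoquinone and (S)-(−)-2-methylbutylamine are bought; drimane numbering (C-1 to C-12) is used for the terpenoid part and primed numbers for the quinone.

**Route**

Step 1
Reactants: 1 (+)-sclareolide
Product: 2 potassium [(1R,2R,4aS,8aS)-2-hydroxy-2,5,5,8a-tetramethyldecahydronaphthalen-1-yl]acetate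
Conditions: KOH (1.05 equiv), MeOH/H2O, reflux; evaporate, dry (toluene azeotrope)
Reagents that add atoms: potassium hydroxide, [K+].[OH-]
Why: Lactone saponification by acyl–oxygen cleavage leaves all four stereocentres untouched, and the γ-hydroxy carboxylate salt cannot relactonise and is the form needed for oxidative decarboxylation.

Step 2
Reactants: 2 potassium [(1R,2R,4aS,8aS)-2-hydroxy-2,5,5,8a-tetramethyldecahydronaphthalen-1-yl]acetate; 3 2,5-dimethoxy-1,4-benzoquinone (3 equiv)
Product: 5 3-{[(1R,2R,4aS,8aS)-2-hydroxy-2,5,5,8a-tetramethyldecahydronaphthalen-1-yl]methyl}-2,5-dimethoxy-1,4-benzoquinone, via 3-{[(1R,2R,4aS,8aS)-2-hydroxy-2,5,5,8a-tetramethyldecahydronaphthalen-1-yl]methyl}-2,5-dimethoxybenzene-1,4-diol 4 (not isolated)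
Conditions: 9-mesityl-3,6-di-tert-butyl-10-phenylacridinium BF4 (5 mol%), MeCN/DMSO/H2O, 450 nm LEDs, 25 °C, Ar
Reagents that add atoms: none
Why: Photoredox oxidative decarboxylation gives the primary C-11 radical, which adds Giese/Jacobsen–Torssell-type to the only free position of 3; the adduct is reduced to hydroquinone 4 and re-oxidised by excess 3, and no stereocentre is touched.

Step 3
Reactants: 5 3-{[(1R,2R,4aS,8aS)-2-hydroxy-2,5,5,8a-tetramethyldecahydronaphthalen-1-yl]methyl}-2,5-dimethoxy-1,4-benzoquinone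
Product: 7 2,5-dimethoxy-3-{[(1R,2S,8aS)-1,2,5,5-tetramethyl-1,2,3,5,6,7,8,8a-octahydronaphthalen-1-yl]methyl}-1,4-benzoquinone, via the 8-O-trifluoromethanesulfonate of 5 6 (not isolated)
Conditions: Tf2O (1.3 equiv), 2,6-di-tert-butyl-4-methylpyridine (3 equiv), CH2Cl2, −78 → −40 °C; Et3N quench
Reagents that add atoms: none
Why: Proposed new method: a base-buffered, kinetically terminated friedo-type 1,2-shift cascade – triflate 6 ionises to the C-8 cation, and three suprafacial shifts fixed by the sclareolide stereocentres (H-9α→C-8 gives 8S with 8β-CH3; CH3-10β→C-9 gives the 9R quaternary centre with the CH2-quinone arm on the α face; H-5α→C-10 gives 10S) relay the charge to C-5, the tertiary site furthest from the electron-poor quinone; because the hindered pyridine is the only base and no free Brønsted acid is present, proton loss should be irreversible and Hofmann-type, taking the exposed C-6 methylene proton rather than the shielded H-10 methine, so the Δ5(6) olefin cannot equilibrate to the Δ5(10) olefin; closest known reactions are the BF3·OEt2-mediated 1,2-H/1,2-Me shift rearrangement of 8-functionalised aryl drimanes (which ends at the Δ5(10) olefin under equilibrating acid) and Tf2O/hindered-pyridine dehydration of tertiary alcohols.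

Step 4
Reactants: 7 2,5-dimethoxy-3-{[(1R,2S,8aS)-1,2,5,5-tetramethyl-1,2,3,5,6,7,8,8a-octahydronaphthalen-1-yl]methyl}-1,4-benzoquinone; 8 (S)-2-methylbutylamine (1.5 equiv)
Product: 9 2-methoxy-5-{[(2S)-2-methylbutyl]amino}-3-{[(1R,2S,8aS)-1,2,5,5-tetramethyl-1,2,3,5,6,7,8,8a-octahydronaphthalen-1-yl]methyl}-1,4-benzoquinone
Conditions: EtOH, 25 °C
Reagents that add atoms: none
Why: Vinylogous-ester aminolysis (addition–elimination) occurs at the unhindered C-5′ methoxy carbon, the C-2′ methoxy being shielded by the neopentyl-type CH2; the amine stereocentre is not involved.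

Step 5
Reactants: 9 2-methoxy-5-{[(2S)-2-methylbutyl]amino}-3-{[(1R,2S,8aS)-1,2,5,5-tetramethyl-1,2,3,5,6,7,8,8a-octahydronaphthalen-1-yl]methyl}-1,4-benzoquinone
Product: 11 nakijiquinone J, via the potassium 2′-oxido salt of nakijiquinone J 10 (not isolated)
Conditions: 2 M aq KOH (5 equiv), MeOH, 50 °C; then cold 1 M HCl to pH 3
Reagents that add atoms: potassium hydroxide, [K+].[OH-]
Why: Vinylogous-ester saponification (hydroxide addition–elimination at C-2′) removes the only remaining methoxy group, while the vinylogous amide is far less electrophilic and the olefin and stereocentres are inert to aqueous base.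

**Compound list**

1 | (+)-sclareolide, (3aR,5aS,9aS,9bR)-3a,6,6,9a-tetramethyldecahydronaphtho[2,1-b]furan-2(1H)-one | O=C1C[C@@H]2[C@@]3(C)CCCC(C)(C)[C@@H]3CC[C@@]2(C)O1 | starting material
2 | potassium [(1R,2R,4aS,8aS)-2-hydroxy-2,5,5,8a-tetramethyldecahydronaphthalen-1-yl]acetate | [K+].[O-]C(=O)C[C@@H]1[C@@]2(C)CCCC(C)(C)[C@@H]2CC[C@@]1(C)O | intermediate
3 | 2,5-dimethoxy-1,4-benzoquinone | COC1=CC(=O)C(OC)=CC1=O | starting material
4 | 3-{[(1R,2R,4aS,8aS)-2-hydroxy-2,5,5,8a-tetramethyldecahydronaphthalen-1-yl]methyl}-2,5-dimethoxybenzene-1,4-diol | COc1cc(O)c(OC)c(C[C@@H]2[C@@]3(C)CCCC(C)(C)[C@@H]3CC[C@@]2(C)O)c1O | intermediate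
5 | 3-{[(1R,2R,4aS,8aS)-2-hydroxy-2,5,5,8a-tetramethyldecahydronaphthalen-1-yl]methyl}-2,5-dimethoxy-1,4-benzoquinone (8α-hydroxydrimane, C-11 bonded to C-3′) | COC1=CC(=O)C(OC)=C(C[C@@H]2[C@@]3(C)CCCC(C)(C)[C@@H]3CC[C@@]2(C)O)C1=O | intermediate
6 | 8-O-trifluoromethanesulfonate of 5 | COC1=CC(=O)C(OC)=C(C[C@@H]2[C@@]3(C)CCCC(C)(C)[C@@H]3CC[C@@]2(C)OS(=O)(=O)C(F)(F)F)C1=O | intermediate
7 | 2,5-dimethoxy-3-{[(1R,2S,8aS)-1,2,5,5-tetramethyl-1,2,3,5,6,7,8,8a-octahydronaphthalen-1-yl]methyl}-1,4-benzoquinone (8β,9β-dimethyl, 9α-CH2, 10α-H, Δ5(6)) | COC1=CC(=O)C(OC)=C(C[C@@]2(C)[C@@H]3CCCC(C)(C)C3=CC[C@@H]2C)C1=O | intermediate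
8 | (S)-2-methylbutylamine | CC[C@H](C)CN | starting material
9 | 2-methoxy-5-{[(2S)-2-methylbutyl]amino}-3-{[(1R,2S,8aS)-1,2,5,5-tetramethyl-1,2,3,5,6,7,8,8a-octahydronaphthalen-1-yl]methyl}-1,4-benzoquinone | CC[C@H](C)CNC1=CC(=O)C(OC)=C(C[C@@]2(C)[C@@H]3CCCC(C)(C)C3=CC[C@@H]2C)C1=O | intermediate
10 | potassium 2′-oxido salt of nakijiquinone J | [K+].CC[C@H](C)CNC1=CC(=O)C([O-])=C(C[C@@]2(C)[C@@H]3CCCC(C)(C)C3=CC[C@@H]2C)C1=O | intermediate
11 | nakijiquinone J, 2-hydroxy-5-{[(2S)-2-methylbutyl]amino}-3-{[(1R,2S,8aS)-1,2,5,5-tetramethyl-1,2,3,5,6,7,8,8a-octahydronaphthalen-1-yl]methyl}-1,4-benzoquinone | CC[C@H](C)CNC1=CC(=O)C(O)=C(C[C@@]2(C)[C@@H]3CCCC(C)(C)C3=CC[C@@H]2C)C1=O | target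

**Step count and risks**

Total step count: 5. Longest linear sequence: 5 (1 → 2 → 5 → 7 → 9 → 11).

Steps most likely to fail:

Step 2 (photoredox coupling). The hindered primary radical may be trapped poorly by the electron-rich, light-absorbing quinone. The fallback sets out from 1 and comes back at 5, and excises C-12 before the coupling. DIBAL-H reduces 1 to sclareolide lactol F1. Suárez alkoxy-radical β-fragmentation (PhI(OAc)2, I2, hν) then gives 11-iodo-12-nordriman-8α-yl formate F2. The same C-11 radical is generated from the iodide by Mn2(CO)10/blue-light iodine abstraction in the presence of excess 3, giving the 8-O-formate of 5 F3. K2CO3/MeOH removes the formate and returns 5.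

Step 3 (the proposed new step). Possible failures are early E1 exit to unrearranged drimenes, leakage to the Δ1(10) or Δ5(10) olefins, over-shift of a C-4 methyl, or capture of the cation by a quinone oxygen. The fallback uses known chemistry, sets out from 5 and comes back at 7. Compound 5 is put through the established Lewis-acid version of the cascade (BF3·OEt2, CH2Cl2, −78 → −20 °C), which should stop at the tetrasubstituted Δ5(10) olefin F4. F4 is then equilibrated with catalytic TsOH (benzene, 50 °C). Isomer 7 is expected to be the more stable C-10 epimer, since all large groups on ring B are equatorial. It is separated on AgNO3-impregnated silica and F4 is recycled.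

Step 5 (final demethylative hydrolysis). Attack at the hindered C-2′ may be slow and may compete with hydrolysis of the amino group. The fallback sets out from 7 and comes back at 11, and reverses the order. Both methoxy groups of 7 are hydrolysed (2 M KOH, MeOH/H2O, reflux; HCl) to the 2,5-dihydroxy-3-alkyl-1,4-benzoquinone F5. F5 is condensed with 8 (EtOH, cat. AcOH, 50 °C) at the unhindered C-5′ hydroxyl (embelin-type amination) to give 11 directly.

**Further compounds**

F1 | step 2 | sclareolide lactol (12-hemiacetal, anomeric mixture) | OC1C[C@@H]2[C@@]3(C)CCCC(C)(C)[C@@H]3CC[C@@]2(C)O1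
F2 | step 2 | 11-iodo-12-nordriman-8α-yl formate | IC[C@@H]1[C@@]2(C)CCCC(C)(C)[C@@H]2CC[C@@]1(C)OC=O
F3 | step 2 | 8-O-formate of 5 | COC1=CC(=O)C(OC)=C(C[C@@H]2[C@@]3(C)CCCC(C)(C)[C@@H]3CC[C@@]2(C)OC=O)C1=O
F4 | step 3 | Δ5(10) isomer of 7, 2,5-dimethoxy-3-{[(1R,2S)-1,2,5,5-tetramethyl-1,2,3,4,5,6,7,8-octahydronaphthalen-1-yl]methyl}-1,4-benzoquinone | COC1=CC(=O)C(OC)=C(C[C@@]2(C)C3=C(CC[C@@H]2C)C(C)(C)CCC3)C1=O
F5 | step 5 | 2,5-dihydroxy-3-{[(1R,2S,8aS)-1,2,5,5-tetramethyl-1,2,3,5,6,7,8,8a-octahydronaphthalen-1-yl]methyl}-1,4-benzoquinone | OC1=CC(=O)C(O)=C(C[C@@]2(C)[C@@H]3CCCC(C)(C)C3=CC[C@@H]2C)C1=O
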